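Asked is how long the chains of the north-west flask are by 5.0 h: monomer in chains divided by chains begun, living or dead together.

| setting | north-west | south-west | flask |
|---|---|---|---|
| free monomer | 2.2 M | 2.2 M | 2.2 M |
| transfer agent | 0.022 M | 0.022 M | 0.0220 M |
| protic impurity | 1.1 M | 1.1 M | 1.10 M |
| pre-initiator | 200 mM | 100 mM | 200 mM |
| remark | the very flask that is asked about, followed so far | run made earlier |  |
| time |  |  | 5.0 h |

| run | time / min | monomer in chains / % | free monomer / % |
|---|---|---|---|
| north-west | 20.0 | 11.5 | 54.1 |
| north-west | 40.0 | 24.3 | 30.7 |
| north-west | 50.0 | 30.4 | 24.1 |
| north-west | 80.0 | 42.3 | 11.1 |
| north-west | 90.0 | 46.8 | 9.0 |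
| south-west | 25.0 | 9.8 | 52.1 |
| south-west | 50.0 | 17.9 | 38.6 |
| south-west | 80.0 | 24.3 | 27.8 |
| south-west | 90.0 | 27.6 | 24.1 |
| south-west | 120 | 34.1 | 18.8 |

(each reading ± 1 percentage point)

- whether the average number of monomer units in a chain (chains begun, living or dead) reaches 3.0 by 5.0 h (no / yes)
- average number of monomer units in a chain (chains begun, living or dead) at 5.0 h

- the average divides the monomer in chains by the number of chains begun, living and dead together
- the numbers in the tables scatter with a standard deviation of 1 percentage point
- the earlier runs do not show the number of chains; that part of a forecast is a guess

The top of that fraction can be read from the runs. Free monomer and monomer in chains do not sum to the charge: in the north-west run the missing part goes from 34.4 % at 20.0 min to 44.2 % at 90.0 min, and in the south-west run, with half the pre-initiator, it stands at 47.1 % at 120 min. A one-to-one side reaction with the protic impurity would stop at 50.0 % of the monomer charged, and these readings stay lower than that.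

A first estimate therefore shares the monomer charged beyond the protic impurity among one chain per pre-initiator. This flask gives 5.50 for the spared length, the monomer charged beyond the protic impurity per pre-initiator charged, that is ([free monomer] − [protic impurity])/[pre-initiator].

One objection is that this monomer may not reach chains in time. But north-west free monomer falls from 24.1 % to 9.0 % between 50.0 min and 90.0 min, which, taken as a pseudo-first-order tail, gives a half-time read as 28.1 min, and if that tail held, about 0.0506 % would stand by 5.0 h.

The harder objection is that no run shows the number of chains. If each transfer agent began one more, the length would be 4.95; with the same monomer in chains it would fall short of 3.0 with chains begun above 0.367 M, about twice the pre-initiator charged. The reckoning here commits to yes, with a length near the spared length.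

The forecast says yes, with a length of 6 in a range of 4.3 to 8.5, and holds that reaching 3.0 would fail if “impurity-driven transfer started many additional chains”.

The flask gives yes, with a length of 5.76 at 5.00 h.

    living end + transfer agent → dead chain (kL = 1.30 L mol⁻¹ min⁻¹)
    pre-initiator → initiator (k = 0.0370 min⁻¹)
    free monomer + initiator → living end + monomer in chains (k = 1.40 L mol⁻¹ min⁻¹)
    free monomer + living end → monomer in chains + living end, rate k4*[living end]*[free monomer] (k = 0.120 L mol⁻¹ min⁻¹)
    protic impurity + free monomer → quenched substrate (k = 0.0390 L mol⁻¹ min⁻¹)

In the north-west flask at 5.00 h the protic impurity holds 4.7 % of its own charge, and the spared length, with that remainder added to the monomer charged beyond the impurity, becomes 5.76. In the south-west run, with 100 mM of pre-initiator, the spared length is 11.0, and its last reading at 120 min, free monomer plus monomer in chains per pre-initiator charged, stands at 11.6.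

The data come from a simulation with made-up constants, and the scatter is random.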